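G is the product we want from this flask; in the earlier runs Q comes with it, rises, then falls.

| flask | X | Z | remark | time |
|---|---|---|---|---|
| east | 0.13 M | 3.6 mM | run made earlier |  |
| south-west | 0.13 M | 5.7 mM | run made earlier |  |
| north-east | 0.26 M | 2.6 mM | run made earlier |  |
| flask | 0.13 M | 2.60 mM |  | 6.0 d |

- east (time / d: G / %, Q / %): 0.625: 44.0, 17.3; 1.25: 66.7, 18.0; 1.67: 75.2, 16.1; 2.50: 84.5, 10.9; 3.00: 87.2, 8.2; 4.00: 90.6, 5.4
- south-west (time / d: G / %, Q / %): 0.625: 43.6, 16.7; 1.25: 65.7, 17.7; 1.67: 74.0, 15.8; 2.50: 82.9, 11.0; 3.00: 86.1, 8.8; 4.00: 89.9, 5.6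
- north-east (time / d: G / %, Q / %): 0.250: 19.2, 8.7; 0.500: 38.6, 15.0; 1.04: 62.8, 18.5; 2.08: 82.6, 12.6; 4.00: 93.8, 4.9

(readings scatter by 0.3 percentage points)

- a reading or a percentage of G counts all its forms, free or not

* share of G in G plus Q at 1.0 h
* share of G in G plus Q at 6.0 d

The north-east run has the earliest readings: the share of G in G plus Q is 68.8% at 0.250 d and 72.0% at 0.500 d. Running that line back to zero time gives 65.6%, a reading that we call the branch share, the selectivity: the share of G in G plus Q as the two are first made. Leave Z alone: the east and south-west runs, with different Z, give 71.8% and 72.3% at their first reading.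

The half-life of Q, read from the late east readings, is 1.48 d; 1.0 h, when you come, is far shorter, so expect the branch share in the flask then. The forecast, a little above us early, says 67% then and 98% at 6.0 d, reading “X→G and X→Q in parallel, then Q→G”.

The flask gives 66.8% and 97.0%.

    X → D (k = 0.0743 h⁻¹)
    D ⇌ G (K = 11.3, k = 0.546 h⁻¹)
    D ⇌ Q (K = 6.51, k = 0.271 h⁻¹)
    J ⇌ G, rate k4*(cs4 - [G]) while solid is left; crystals form when [G] > cs4 (solubility = 4.30 mM, k = 8.63 h⁻¹)
    X + Z → L (k = 961 M⁻¹ h⁻¹)

In the flask, by 0.600 d, X was down to 33.6% and G stood at 43.2%, of which 39.6% was crystals J, while L held 2.00% and Z was at 0%; the reaction of X and Z to L makes no difference to either share . With the flask's X at 0.465% by 3.00 d, Q fell from 8.70% to 2.89% at 6.00 d as G reached 94.8%. The neighbour flask charged with 0.033 M of X stands at 66.8% at 1.0 h, against the branch share of 65.6%, but ends at 90.9%, with Q at 8.31%.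

Readings and results are simulated on assumed constants; noise was put on by code.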